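The readings come from a simulation for substances that don't exist; scatter was added.

I reckon this flask from the two earlier runs rather than spend a third trial on it, and for that I need the substrate level at which the rate has fallen to half its first-order value.

| flask | substrate | free catalyst | impurity | remark | time |
|---|---|---|---|---|---|
| delta | 8 mM (fed, over 8.0 min) | 14 µM | 4.2 µM | run made earlier |  |
| eta | 32 mM (fed, over 8.0 min) | 14 µM | 4.2 µM | run made earlier |  |
| flask | 16 mM (fed, over 8.0 min) | 14 µM | 4.2 µM |  | 80 min |

| run | time / min | substrate / % | product / % |
|---|---|---|---|
| delta | 6.00 | 67 | 9 |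
| delta | 10.0 | 78 | 23 |
| delta | 20.0 | 49 | 49 |
| delta | 30.0 | 27 | 71 |
| delta | 50.0 | 9 | 90 |
| delta | 80.0 | 4 | 99 |
| eta | 6.00 | 67 | 8 |
| eta | 10.0 | 83 | 15 |
| eta | 20.0 | 65 | 35 |
| eta | 30.0 | 45 | 53 |
| eta | 50.0 | 22 | 82 |
| eta | 80.0 | 6 | 92 |

(standard deviation of a reading: 1.5 percentage points)

- percentages count the whole charge, also what has not yet gone in

- concentration of substrate at 80 min, in mM
- concentration of product at 80 min, in mM

The flask and both runs hold the same 14 µM of free catalyst and 4.2 µM of impurity, so whatever the impurity does to the catalyst is already inside the readings.

First, the feed. In this flask substrate enters at 2.00 mM/min. The delta run, on its own feed, shows substrate piling up: at 6.00 min it reads 67% substrate and 9% product.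

Then the middle. Between 10.0 min and 30.0 min the eta run, at a mean of 20.5 mM, loses substrate at 0.608 mM/min.

Last, the tail. From 20.0 min to 50.0 min substrate in the delta run falls with a first-order constant of 0.0565 /min, a reading with its scatter, which I take as k.

If rate = k·c/(1 + c/K), these two readings give, with their scatter, the crossing concentration K, the substrate level at which the rate is half the first-order value (the Michaelis constant):

K = 22.7 mM

The flask's charge of 16 mM lies below it. Integrated, the rate law reads

ln(c_start/c) + (c_start − c)/K = k·t

I start at 10.0 min, with the mean share of both runs: c_start = 12.9 mM. Dropping the small c from the second term, 70.0 min later: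

c(substrate) = 0.436 mM, c(product) = 15.6 mM

The forecast, reading the runs as “roughly Michaelis-Menten”, puts substrate at 0.55 mM and product at 15.4 mM, so its substrate stands above mine.

The flask gives 0.466 mM of substrate and 15.5 mM of product.

    free catalyst + impurity → spent catalyst (k = 3.10 × 10⁵ /M/s)
    substrate + free catalyst → catalyst intermediate A (k = 92.0 /M/s)
    catalyst intermediate A ⇌ catalyst intermediate B (K = 1.70, k = 7.00 /s)
    catalyst intermediate B → free catalyst + product (k = 5.70 /s)

That substrate lies far below K, on the pseudo-first-order side. At 21.3 min the step joining substrate to free catalyst has a substrate half-life of 17 min, short against the 80 min of the run, and 2.9% of the charge is left as substrate at the end. A neighbouring flask charged with 6.4 mM of substrate holds, on delta's share at 10.0 min, an estimated 4.99 mM, and the same K and k give 0.119 mM of substrate at 80 min. Computed, it holds 0.133 mM of substrate and 6.27 mM of product.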